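**Plan**

1. Ring numbering used here: C1 bears the C17 chain, C2 the methyl, C3 is C=O, C4 is CH, C5 bears OMe, C6 is C=O. The meta oxygens at C3 and C5, next to a one-carbon group at C2 and the alkyl group at C1, are the folding pattern of a 6-alkylresorcylate, so the six-membered ring can be opened to a 3,5,7-triketo ester whose ester carbon is the C2 methyl.
2. Retrosynthetic cuts, in order: C6=O (phenol oxidation), O–CH3 at C5, the C2 methyl back to CO2Me, ring bond C1–C2 (aldol, opens the only ring), bond C6–C1 of the open chain (acylation of methyl 3,5-dioxohexanoate by a C18 acid), then in the side chain C16'–C17', the four C–CH3 bonds at C9', C11', C13', C15' and the bonds C10'–C11', C12'–C13', C14'–C15'.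
3. Forward: the chain is grown from O-silylated undec-10-en-1-ol by three methylalumination–vinylation cycles and a fourth methylalumination–oxidation, capped with methyl, oxidised to the C18 acid and joined to the dioxohexanoate trianion. The only ring then closes (step 10) and is adjusted by O-methylation, reduction of the ester to methyl and oxidation to the quinone.
4. Stereochemistry: all four centres come from catalyst-controlled Zr-catalysed methylalumination with one enantiomer of the zirconocene (all-syn array). Wrong-face events appear as diastereomers, to be removed at alcohol 16, and no later step touches these centres.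

Key step: step 10

Remark (assumption): (−)-(NMI)2ZrCl2 is taken to deliver methyl to the alkene face that gives the (R)-2-methylalkyl metal in every cycle, and the species formed on Al-to-Zn exchange is written as the alkylzinc triflate.

Remark: the CIP descriptors of the chain centres change along the route (for example 12S in 11 but 12R in 14) only because the priorities of the chain ends change; all four methyl groups stay on the same side of the extended chain.

**Route**

Step 1
Reactants: 1 undec-10-en-1-ol; 2 tert-butyl(chloro)dimethylsilane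
Product: 3 tert-butyldimethyl(undec-10-en-1-yloxy)silane
Conditions: imidazole, DMF, rt
Reagents that add atoms: tert-butyl(chloro)dimethylsilane 2, CC(C)(C)[Si](C)(C)Cl
Why: Imidazole-promoted silylation of a primary alcohol (silyl ether protection) removes the acidic O–H that would consume the alane, and the remote ether is inert to Me3Al and to the palladium coupling; no stereocentre is involved.

Step 2
Reactants: 3 tert-butyldimethyl(undec-10-en-1-yloxy)silane; 4 trimethylaluminium; 5 bromoethene
Product: 8 tert-butyldimethyl{[(10R)-10-methyltridec-12-en-1-yl]oxy}silane, via alkyldimethylalane 6 (not isolated), via alkylzinc triflate 7 (not isolated)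
Conditions: Me3Al, (−)-bis(1-neomenthylindenyl)zirconium dichloride [(−)-(NMI)2ZrCl2] (5 mol%), CH2Cl2, rt; evaporate; Zn(OSO2CF3)2, DMF, 70 °C; CH2=CHBr, PdCl2(DPEphos) (3 mol%), i-Bu2AlH (6 mol%), DMF, rt
Reagents that add atoms: trimethylaluminium 4, C[Al](C)C; bromoethene 5, C=CBr
Why: Zr-catalysed asymmetric carboalumination (ZACA reaction) adds Me–Al across the terminal alkene with the chiral zirconocene choosing the alkene face so that C10 becomes R, and the isoalkylalane, after Al-to-Zn exchange, undergoes Pd-catalysed Negishi coupling with vinyl bromide (i-Bu2AlH reducing the dichloride complex to zerovalent palladium) to restore a terminal alkene for the next cycle.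

Step 3
Reactants: 8 tert-butyldimethyl{[(10R)-10-methyltridec-12-en-1-yl]oxy}silane; 4 trimethylaluminium; 5 bromoethene
Product: 11 tert-butyl{[(10R,12S)-10,12-dimethylpentadec-14-en-1-yl]oxy}dimethylsilane, via alkyldimethylalane 9 (not isolated), via alkylzinc triflate 10 (not isolated)
Conditions: Me3Al, (−)-(NMI)2ZrCl2 (5 mol%), CH2Cl2, rt; evaporate; Zn(OSO2CF3)2, DMF, 70 °C; CH2=CHBr, PdCl2(DPEphos) (3 mol%), i-Bu2AlH (6 mol%), DMF, rt
Reagents that add atoms: trimethylaluminium 4, C[Al](C)C; bromoethene 5, C=CBr
Why: Second ZACA–Negishi vinylation cycle, in which the same catalyst enantiomer again dictates the face of methyl delivery to the 4-methyl-1-alkene and so places the new methyl 1,3-syn to the first (C12, S by priority), a wrong-face event giving a diastereomer and not the enantiomer.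

Step 4
Reactants: 11 tert-butyl{[(10R,12S)-10,12-dimethylpentadec-14-en-1-yl]oxy}dimethylsilane; 4 trimethylaluminium; 5 bromoethene
Product: 14 tert-butyldimethyl{[(10R,12R,14S)-10,12,14-trimethylheptadec-16-en-1-yl]oxy}silane, via alkyldimethylalane 12 (not isolated), via alkylzinc triflate 13 (not isolated)
Conditions: Me3Al, (−)-(NMI)2ZrCl2 (5 mol%), CH2Cl2, rt; evaporate; Zn(OSO2CF3)2, DMF, 70 °C; CH2=CHBr, PdCl2(DPEphos) (3 mol%), i-Bu2AlH (6 mol%), DMF, rt
Reagents that add atoms: trimethylaluminium 4, C[Al](C)C; bromoethene 5, C=CBr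
Why: Third ZACA–Negishi vinylation cycle under the same catalyst control, setting C14 syn to C12 and again ending in a 4-methyl-1-alkene terminus.

Step 5
Reactants: 14 tert-butyldimethyl{[(10R,12R,14S)-10,12,14-trimethylheptadec-16-en-1-yl]oxy}silane; 4 trimethylaluminium
Product: 16 (2R,4R,6R,8R)-17-[(tert-butyldimethylsilyl)oxy]-2,4,6,8-tetramethylheptadecan-1-ol, via alkyldimethylalane 15 (not isolated)
Conditions: Me3Al, (−)-(NMI)2ZrCl2 (5 mol%), CH2Cl2, rt; then O2 (1 atm), 0 °C to rt; aq. NaOH; chromatography on silica
Reagents that add atoms: trimethylaluminium 4, C[Al](C)C; dioxygen, O=O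
Why: A fourth ZACA methylalumination sets the last centre (C2 of 16, R) by catalyst control, and oxidation of the C–Al bond with O2 leaves that centre untouched and gives the 2-methylalkan-1-ol, the polar handle at which minor diastereomers should be separable.

Step 6
Reactants: 16 (2R,4R,6R,8R)-17-[(tert-butyldimethylsilyl)oxy]-2,4,6,8-tetramethylheptadecan-1-ol; 17 4-methylbenzenesulfonyl chloride
Product: 18 (2R,4R,6R,8R)-17-[(tert-butyldimethylsilyl)oxy]-2,4,6,8-tetramethylheptadecyl 4-methylbenzenesulfonate
Conditions: TsCl, pyridine, CH2Cl2, 0 °C to rt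
Reagents that add atoms: 4-methylbenzenesulfonyl chloride 17, Cc1ccc(cc1)S(Cl)(=O)=O
Why: Sulfonylation of the primary alcohol (tosylate formation) activates C1 for substitution without touching the adjacent stereocentre or the silyl ether.

Step 7
Reactants: 18 (2R,4R,6R,8R)-17-[(tert-butyldimethylsilyl)oxy]-2,4,6,8-tetramethylheptadecyl 4-methylbenzenesulfonate; 19 methyllithium
Product: 20 tert-butyldimethyl{[(10R,12R,14S,16S)-10,12,14,16-tetramethyloctadecyl]oxy}silane
Conditions: CuI, MeLi (2 equiv per Cu), Et2O, 0 °C; then 18, −20 to 0 °C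
Reagents that add atoms: methyllithium 19, [Li]C (delivered as lithium dimethylcuprate)
Why: Lithium dimethylcuprate displaces the primary tosylate in an SN2-type organocuprate coupling, turning CH2OTs into the terminal ethyl group; substitution occurs at a CH2 carbon, so the neighbouring stereocentre is unaffected.

Step 8
Reactants: 20 tert-butyldimethyl{[(10R,12R,14S,16S)-10,12,14,16-tetramethyloctadecyl]oxy}silane
Product: 21 (10R,12R,14S,16S)-10,12,14,16-tetramethyloctadecanoic acid
Conditions: CrO3, H2SO4, H2O, acetone, 0 °C to rt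
Reagents that add atoms: water, O
Why: Jones oxidation, in which the aqueous acid of the reagent cleaves the primary silyl ether and the freed alcohol is oxidised through the aldehyde hydrate to the acid in the same flask; the nearest stereocentre is eight methylenes away and the saturated chain holds nothing else oxidisable under these conditions.

Step 9
Reactants: 21 (10R,12R,14S,16S)-10,12,14,16-tetramethyloctadecanoic acid; 22 1,1'-carbonyldiimidazole; 23 methyl 3,5-dioxohexanoate
Product: 26 methyl (16R,18R,20S,22S)-16,18,20,22-tetramethyl-3,5,7-trioxotetracosanoate, via acyl imidazole 24 (not isolated), via trilithium trianion 25 (not isolated)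
Conditions: 21, CDI, THF, rt; separately 23 (2.2 equiv), LiN(i-Pr)2 (3 equiv per 23), THF, 0 °C; combine at −78 °C, warm to −20 °C; cold dilute HCl; crude product used directly
Reagents that add atoms: methyl 3,5-dioxohexanoate 23, COC(=O)CC(=O)CC(C)=O
Why: The acid is activated as its N-acylimidazole and the trianion of the dioxo ester, whose terminal C6 carbanion is the last formed and most nucleophilic site, is C-acylated there in a Claisen-type polyanion acylation, the excess trianion taking up the proton of the more acidic product.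

Step 10
Reactants: 26 methyl (16R,18R,20S,22S)-16,18,20,22-tetramethyl-3,5,7-trioxotetracosanoate
Product: 28 methyl 2,4-dihydroxy-6-[(9R,11R,13S,15S)-9,11,13,15-tetramethylheptadecyl]benzoate, via aldol adduct 27 (not isolated)
Conditions: K2CO3, MeOH–CH2Cl2, rt; then HCl in MeOH, rt
Reagents that add atoms: none
Why: Carbonate deprotonates the C2 methylene of 26, its most acidic C–H because it lies between the ester and the C3 ketone, and this enolate adds to the C7 ketone to give the hydroxy-cyclohexanedione 27, which loses water (completed by methanolic HCl) and enolises at C3 and C5 to the aromatic resorcylate, so forming the C2–C7 bond that joins the ester-bearing and the alkyl-bearing ring carbons. The closest known reaction type is the biomimetic intramolecular aldol aromatisation of 3,5,7-triketo esters to 6-alkylresorcylates. The single ring closes in a favoured 6-exo-trig mode, 6-(enolexo)-exo-trig with respect to the ester enolate. No stereocentre is created, since the two sp3 ring centres of 27 vanish on aromatisation, and the four chain centres lie at least nine atoms from any acidic position. The step needs aldol closure in preference to Claisen closure of C6 onto the ester, to O-cyclisation to a pyranone and to attack of C8 on the C3 ketone; the doubly activated C2–H, the mild carbonate base in methanol (degenerate transesterification, no chelating metal to favour the Claisen mode) and the low acidity of C8–H, which is alpha to one carbonyl only, should secure this.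

Step 11
Reactants: 28 methyl 2,4-dihydroxy-6-[(9R,11R,13S,15S)-9,11,13,15-tetramethylheptadecyl]benzoate; 29 iodomethane
Product: 30 methyl 2-hydroxy-4-methoxy-6-[(9R,11R,13S,15S)-9,11,13,15-tetramethylheptadecyl]benzoate
Conditions: MeI (1.1 equiv), K2CO3 (1.2 equiv), acetone, rt to 40 °C
Reagents that add atoms: iodomethane 29, CI
Why: Williamson-type O-methylation with a limited amount of MeI should occur at the 4-hydroxyl only, because the 2-hydroxyl is held in a hydrogen bond to the ester carbonyl and is both less acidic and less nucleophilic.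

Step 12
Reactants: 30 methyl 2-hydroxy-4-methoxy-6-[(9R,11R,13S,15S)-9,11,13,15-tetramethylheptadecyl]benzoate
Product: 31 2-(hydroxymethyl)-5-methoxy-3-[(9R,11R,13S,15S)-9,11,13,15-tetramethylheptadecyl]phenol
Conditions: LiAlH4 (excess), THF, 0 to 50 °C; Rochelle salt work-up
Reagents that add atoms: none
Why: Hydride reduction of the aryl ester by LiAlH4 gives the benzylic alcohol, an excess and gentle warming overcoming the deactivation by the ortho phenoxide, while the aryl methyl ether and the alkyl chain are inert.

Step 13
Reactants: 31 2-(hydroxymethyl)-5-methoxy-3-[(9R,11R,13S,15S)-9,11,13,15-tetramethylheptadecyl]phenol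
Product: 32 5-methoxy-2-methyl-3-[(9R,11R,13S,15S)-9,11,13,15-tetramethylheptadecyl]phenol
Conditions: H2 (1 atm), Pd/C, EtOAc–AcOH, rt
Reagents that add atoms: none
Why: Palladium-catalysed hydrogenolysis cleaves the benzylic C–O bond, which is activated by the ortho hydroxyl and para methoxy groups, to leave the aryl methyl group; the arene and the ether are not reduced at atmospheric pressure.

Step 14
Reactants: 32 5-methoxy-2-methyl-3-[(9R,11R,13S,15S)-9,11,13,15-tetramethylheptadecyl]phenol; 33 potassium nitrosodisulfonate
Product: 34 5-methoxy-2-methyl-3-[(9R,11R,13S,15S)-9,11,13,15-tetramethylheptadecyl]cyclohexa-2,5-diene-1,4-dione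
Conditions: (KSO3)2NO (2.5 equiv), KH2PO4, H2O–acetone–CH2Cl2, rt
Reagents that add atoms: potassium nitrosodisulfonate 33, [K+].[K+].[O]N(S(=O)(=O)[O-])S(=O)(=O)[O-]
Why: Teuber oxidation, in which the nitroxyl radical abstracts the phenolic hydrogen, a second equivalent couples at the unsubstituted para carbon and loss of imidodisulfonate gives the 1,4-quinone, the free para position between the chain and the methoxy group being the only site that leads to the para-quinone.

**Compound list**

1 | undec-10-en-1-ol | OCCCCCCCCCC=C | starting material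
2 | tert-butyl(chloro)dimethylsilane | CC(C)(C)[Si](C)(C)Cl | starting material
3 | tert-butyldimethyl(undec-10-en-1-yloxy)silane | CC(C)(C)[Si](C)(C)OCCCCCCCCCC=C | intermediate
4 | trimethylaluminium | C[Al](C)C | starting material
5 | bromoethene (vinyl bromide) | C=CBr | starting material
6 | {(2R)-11-[(tert-butyldimethylsilyl)oxy]-2-methylundecyl}dimethylalane (formed in the flask, step 2) | CC(C)(C)[Si](C)(C)OCCCCCCCCC[C@@H](C)C[Al](C)C | intermediate
7 | {(2R)-11-[(tert-butyldimethylsilyl)oxy]-2-methylundecyl}zinc trifluoromethanesulfonate (formed in the flask, step 2) | CC(C)(C)[Si](C)(C)OCCCCCCCCC[C@@H](C)C[Zn]OS(=O)(=O)C(F)(F)F | intermediate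
8 | tert-butyldimethyl{[(10R)-10-methyltridec-12-en-1-yl]oxy}silane | CC(C)(C)[Si](C)(C)OCCCCCCCCC[C@@H](C)CC=C | intermediate
9 | {(2R,4R)-13-[(tert-butyldimethylsilyl)oxy]-2,4-dimethyltridecyl}dimethylalane (formed in the flask, step 3) | CC(C)(C)[Si](C)(C)OCCCCCCCCC[C@@H](C)C[C@@H](C)C[Al](C)C | intermediate
10 | {(2R,4R)-13-[(tert-butyldimethylsilyl)oxy]-2,4-dimethyltridecyl}zinc trifluoromethanesulfonate (formed in the flask, step 3) | CC(C)(C)[Si](C)(C)OCCCCCCCCC[C@@H](C)C[C@@H](C)C[Zn]OS(=O)(=O)C(F)(F)F | intermediate
11 | tert-butyl{[(10R,12S)-10,12-dimethylpentadec-14-en-1-yl]oxy}dimethylsilane | CC(C)(C)[Si](C)(C)OCCCCCCCCC[C@@H](C)C[C@@H](C)CC=C | intermediate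
12 | {(2R,4R,6R)-15-[(tert-butyldimethylsilyl)oxy]-2,4,6-trimethylpentadecyl}dimethylalane (formed in the flask, step 4) | CC(C)(C)[Si](C)(C)OCCCCCCCCC[C@@H](C)C[C@@H](C)C[C@@H](C)C[Al](C)C | intermediate
13 | {(2R,4R,6R)-15-[(tert-butyldimethylsilyl)oxy]-2,4,6-trimethylpentadecyl}zinc trifluoromethanesulfonate (formed in the flask, step 4) | CC(C)(C)[Si](C)(C)OCCCCCCCCC[C@@H](C)C[C@@H](C)C[C@@H](C)C[Zn]OS(=O)(=O)C(F)(F)F | intermediate
14 | tert-butyldimethyl{[(10R,12R,14S)-10,12,14-trimethylheptadec-16-en-1-yl]oxy}silane | CC(C)(C)[Si](C)(C)OCCCCCCCCC[C@@H](C)C[C@@H](C)C[C@@H](C)CC=C | intermediate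
15 | {(2R,4R,6R,8R)-17-[(tert-butyldimethylsilyl)oxy]-2,4,6,8-tetramethylheptadecyl}dimethylalane (formed in the flask, step 5) | CC(C)(C)[Si](C)(C)OCCCCCCCCC[C@@H](C)C[C@@H](C)C[C@@H](C)C[C@@H](C)C[Al](C)C | intermediate
16 | (2R,4R,6R,8R)-17-[(tert-butyldimethylsilyl)oxy]-2,4,6,8-tetramethylheptadecan-1-ol | CC(C)(C)[Si](C)(C)OCCCCCCCCC[C@@H](C)C[C@@H](C)C[C@@H](C)C[C@@H](C)CO | intermediate
17 | 4-methylbenzenesulfonyl chloride | Cc1ccc(cc1)S(Cl)(=O)=O | starting material
18 | (2R,4R,6R,8R)-17-[(tert-butyldimethylsilyl)oxy]-2,4,6,8-tetramethylheptadecyl 4-methylbenzenesulfonate | CC(C)(C)[Si](C)(C)OCCCCCCCCC[C@@H](C)C[C@@H](C)C[C@@H](C)C[C@@H](C)COS(=O)(=O)c1ccc(C)cc1 | intermediate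
19 | methyllithium | [Li]C | starting material
20 | tert-butyldimethyl{[(10R,12R,14S,16S)-10,12,14,16-tetramethyloctadecyl]oxy}silane | CC(C)(C)[Si](C)(C)OCCCCCCCCC[C@@H](C)C[C@@H](C)C[C@@H](C)C[C@@H](C)CC | intermediate
21 | (10R,12R,14S,16S)-10,12,14,16-tetramethyloctadecanoic acid | OC(=O)CCCCCCCC[C@@H](C)C[C@@H](C)C[C@@H](C)C[C@@H](C)CC | intermediate
22 | 1,1'-carbonyldiimidazole | O=C(n1ccnc1)n1ccnc1 | starting material
23 | methyl 3,5-dioxohexanoate | COC(=O)CC(=O)CC(C)=O | starting material
24 | 1-[(10R,12R,14S,16S)-10,12,14,16-tetramethyloctadecanoyl]-1H-imidazole (formed in the flask, step 9) | O=C(CCCCCCCC[C@@H](C)C[C@@H](C)C[C@@H](C)C[C@@H](C)CC)n1ccnc1 | intermediate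
25 | trilithium salt of the 2,4,6-trianion of methyl 3,5-dioxohexanoate (formed in the flask, step 9) | [Li+].[Li+].[Li+].COC(=O)[CH-]C(=O)[CH-]C(=O)[CH2-] | intermediate
26 | methyl (16R,18R,20S,22S)-16,18,20,22-tetramethyl-3,5,7-trioxotetracosanoate | COC(=O)CC(=O)CC(=O)CC(=O)CCCCCCCC[C@@H](C)C[C@@H](C)C[C@@H](C)C[C@@H](C)CC | intermediate
27 | methyl 2-hydroxy-4,6-dioxo-2-[(9R,11R,13S,15S)-9,11,13,15-tetramethylheptadecyl]cyclohexane-1-carboxylate (ring centres undefined; formed in the flask, step 10) | COC(=O)C1C(=O)CC(=O)CC1(O)CCCCCCCC[C@@H](C)C[C@@H](C)C[C@@H](C)C[C@@H](C)CC | intermediate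
28 | methyl 2,4-dihydroxy-6-[(9R,11R,13S,15S)-9,11,13,15-tetramethylheptadecyl]benzoate | COC(=O)c1c(O)cc(O)cc1CCCCCCCC[C@@H](C)C[C@@H](C)C[C@@H](C)C[C@@H](C)CC | intermediate
29 | iodomethane | CI | starting material
30 | methyl 2-hydroxy-4-methoxy-6-[(9R,11R,13S,15S)-9,11,13,15-tetramethylheptadecyl]benzoate | COC(=O)c1c(O)cc(OC)cc1CCCCCCCC[C@@H](C)C[C@@H](C)C[C@@H](C)C[C@@H](C)CC | intermediate
31 | 2-(hydroxymethyl)-5-methoxy-3-[(9R,11R,13S,15S)-9,11,13,15-tetramethylheptadecyl]phenol | OCc1c(O)cc(OC)cc1CCCCCCCC[C@@H](C)C[C@@H](C)C[C@@H](C)C[C@@H](C)CC | intermediate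
32 | 5-methoxy-2-methyl-3-[(9R,11R,13S,15S)-9,11,13,15-tetramethylheptadecyl]phenol | Cc1c(O)cc(OC)cc1CCCCCCCC[C@@H](C)C[C@@H](C)C[C@@H](C)C[C@@H](C)CC | intermediate
33 | potassium nitrosodisulfonate (Fremy's salt) | [K+].[K+].[O]N(S(=O)(=O)[O-])S(=O)(=O)[O-] | starting material
34 | 5-methoxy-2-methyl-3-[(9R,11R,13S,15S)-9,11,13,15-tetramethylheptadecyl]cyclohexa-2,5-diene-1,4-dione (CNP0330767.1) | CC[C@H](C)C[C@H](C)C[C@H](C)C[C@H](C)CCCCCCCCC1=C(C)C(=O)C=C(OC)C1=O | target

**Step count**

Total: 14 steps. Longest linear sequence: 14 steps (1 to 34); every other component is a purchased material.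

**Steps most likely to fail**

Step 2. The unbranched alkene 3 carries no second stereocentre, so incomplete enantioface selection in this first methylalumination would be carried forward as a remote epimer that the chromatographic purification at 16 may not remove. The fallback sets out from 3 and isolates the first centre as an alcohol that can be enriched. The same methylalumination is run, but the alane is oxidised with O2 to (2R)-11-[(tert-butyldimethylsilyl)oxy]-2-methylundecan-1-ol F1. Treatment with the lipase of Burkholderia cepacia and vinyl acetate should acetylate the minor (S)-alcohol to (2S)-11-[(tert-butyldimethylsilyl)oxy]-2-methylundecyl acetate F2, which is separated and discarded, leaving F1 in raised enantiomeric purity. F1 is converted with I2, PPh3 and imidazole into tert-butyl{[(10R)-11-iodo-10-methylundecyl]oxy}dimethylsilane F3, and Cu-catalysed coupling of F3 with vinylmagnesium bromide (CuI, THF, −30 to 0 °C) comes back to the route at 8.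

Step 9. The strongly basic trianion may deprotonate the acyl imidazole at its α-methylene, or be acylated on oxygen or twice, so that little C6-acylated triketo ester forms. The fallback sets out from 21, again through its imidazolide 24, but uses a masked and less basic nucleophile. 2,2,6-Trimethyl-4H-1,3-dioxin-4-one is deprotonated with LiN(SiMe3)2 and acetylated with acetyl chloride to 2,2-dimethyl-6-(2-oxopropyl)-4H-1,3-dioxin-4-one F4. Its dianion (LiN(i-Pr)2, 2 equiv, THF, −78 °C) is acylated at the terminal methyl by 24 to give 2,2-dimethyl-6-[(13R,15R,17S,19S)-13,15,17,19-tetramethyl-2,4-dioxohenicosyl]-4H-1,3-dioxin-4-one F5. Heating F5 in toluene with methanol should release acetone, and the acylketene so formed is trapped by methanol as the methyl ester, which comes back to the route at 26.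

Step 10. Ring closure may take the Claisen course (C6 onto the ester) or the O-cyclisation course to a pyranone, or stall at the hydroxy-dione 27. The fallback sets out from 21 through 24 and removes the electrophilic ester from the cyclisation substrate. The dianion of 4-hydroxy-6-methyl-2H-pyran-2-one (LiN(i-Pr)2, THF, −78 °C) is acylated at its 6-methyl group by 24 to give 4-hydroxy-6-[(11R,13R,15S,17S)-11,13,15,17-tetramethyl-2-oxononadecyl]-2H-pyran-2-one F6. Aqueous KOH opens the lactone of F6 to the triketo carboxylate, whose carboxylate cannot accept a Claisen attack, so the same aldol bond is the only carbon–carbon closure left; this should give 2,4-dihydroxy-6-[(9R,11R,13S,15S)-9,11,13,15-tetramethylheptadecyl]benzoic acid F7. Esterification of F7 with Me3SiCHN2 in methanol–toluene returns to the route at 28.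

Further compounds
F1 | step 2 | (2R)-11-[(tert-butyldimethylsilyl)oxy]-2-methylundecan-1-ol | CC(C)(C)[Si](C)(C)OCCCCCCCCC[C@@H](C)CO
F2 | step 2 | (2S)-11-[(tert-butyldimethylsilyl)oxy]-2-methylundecyl acetate | CC(C)(C)[Si](C)(C)OCCCCCCCCC[C@H](C)COC(C)=O
F3 | step 2 | tert-butyl{[(10R)-11-iodo-10-methylundecyl]oxy}dimethylsilane | CC(C)(C)[Si](C)(C)OCCCCCCCCC[C@@H](C)CI
F4 | step 9 | 2,2-dimethyl-6-(2-oxopropyl)-4H-1,3-dioxin-4-one | CC(=O)CC1=CC(=O)OC(C)(C)O1
F5 | step 9 | 2,2-dimethyl-6-[(13R,15R,17S,19S)-13,15,17,19-tetramethyl-2,4-dioxohenicosyl]-4H-1,3-dioxin-4-one | CC1(C)OC(=O)C=C(CC(=O)CC(=O)CCCCCCCC[C@@H](C)C[C@@H](C)C[C@@H](C)C[C@@H](C)CC)O1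
F6 | step 10 | 4-hydroxy-6-[(11R,13R,15S,17S)-11,13,15,17-tetramethyl-2-oxononadecyl]-2H-pyran-2-one | O=C1C=C(O)C=C(CC(=O)CCCCCCCC[C@@H](C)C[C@@H](C)C[C@@H](C)C[C@@H](C)CC)O1
F7 | step 10 | 2,4-dihydroxy-6-[(9R,11R,13S,15S)-9,11,13,15-tetramethylheptadecyl]benzoic acid | OC(=O)c1c(O)cc(O)cc1CCCCCCCC[C@@H](C)C[C@@H](C)C[C@@H](C)C[C@@H](C)CC
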